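The readings were generated by integration for an exercise, and the scatter is random.

A leftover comes first: substrate is charged at 20 mM and partner at 14.0 mM, less than the substrate. If one partner goes into one product, the partner is the limiting reagent, 70.0 % of the substrate charged can become product, and the other 30.0 % finds no partner. The zeta run reads 69.8 % at 1.33 min and 70.4 % at 3.00 min, which sits on that ceiling within the scatter of 0.5 percentage points.

| flask | substrate | partner | free catalyst | remark | time |
|---|---|---|---|---|---|
| beta | 20 mM | 14 mM | 33 µM | run made earlier |  |
| zeta | 20 mM | 14 mM | 200 µM | run made earlier |  |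
| oak | 20 mM | 14.0 mM | 60 µM |  | 6.0 min |
| elm | 20 mM | 14.0 mM | 100 µM |  | 6.0 min |
| larch | 20 mM | 14.0 mM | 150 µM |  | 6.0 min |
| birch | 20 mM | 14.0 mM | 250 µM |  | 6.0 min |
| cedar | 20 mM | 14.0 mM | 300 µM |  | 6.0 min |

- beta (time / min: product / %): 0.250: 10.7; 0.500: 19.8; 1.33: 47.5; 3.00: 68.4
- zeta (time / min: product / %): 0.250: 51.2; 0.500: 68.9; 1.33: 69.8; 3.00: 70.4

(each reading ± 0.5 percentage points)

- "hardly changes" means that all values lie within two and a half points (for a concentration: within two and a half percent of the largest)

- amount of product at the end, in percent of the substrate charged for oak, elm, larch, birch, cedar, in this order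
- the shape of the row from first to last (hardly changes / falls, then rises / rises, then falls / falls all the way / rises all the way)

The rule of thumb at the bench is to count a catalysed flask by catalyst times time. The earlier runs allow a test of it. Beta reads 68.4 % at 3.00 min and zeta reads 68.9 % at 0.500 min, while their products of catalyst and time stand in the ratio 1.01. The two readings differ by 0.5 points, about the scatter of one reading.

So the last beta reading can serve as the unit, since it stands 1.6 points under the ceiling. Oak has 3.64 of that unit: this is the dose margin, a flask's catalyst times its time over the same product for beta at its last reading. By this reckoning oak stands level with beta's last reading near 1.65 min.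

The rule has two borders. Under a margin of one, the readings promise less than the ceiling. At the other end, zeta's last reading stands at a margin of 6.06. Elm reaches just that, 6.06. Cedar reaches 18.2, which is 3.00 times zeta's, so for cedar the rule is an extrapolation. The reckoning here commits to the ceiling for oak and elm, and carries it on to larch, birch and cedar on the strength of zeta's flat readings.

The forecast gives 70 %, 70 %, 70 %, 70 % and 70 %, shape hardly changes, and says “even oak should finish in about 1 to 2 min”.

The flasks give 70.0 %, 70.0 %, 70.0 %, 70.0 % and 70.0 %, shape hardly changes.

    catalyst intermediate C ⇌ by-product + catalyst intermediate D (K = 0.0140 M, k = 130 s⁻¹)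
    substrate + free catalyst → catalyst intermediate A (k = 780 L mol⁻¹ s⁻¹)
    catalyst intermediate B ⇌ catalyst intermediate C (K = 3.70, k = 14.0 s⁻¹)
    partner + catalyst intermediate A ⇌ catalyst intermediate B (K = 200 L mol⁻¹, k = 3800 L mol⁻¹ s⁻¹)
    catalyst intermediate D → free catalyst + product (k = 39.0 s⁻¹)

Oak ends with 0 % of its partner and 30 % of its substrate left. At 3.00 min oak's dose margin is 1.82, and its product already stands at 70.0 %. Elm's margin at 3.00 min is 3.03, with product at 70.0 %.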